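| setting | dawn | winter | flask |
|---|---|---|---|
| substrate | 1 M | 1 M | 1.0 M |
| solid reagent | 1.4 equiv | 2.2 equiv | 1.00 equiv |
| catalyst | 1 mol% | 1 mol% | 1 mol% |
| remark | run made earlier | run made earlier |  |
| time |  |  | 2.0 min |

| dawn: time / min | dawn: product / % | winter: time / min | winter: product / % |
|---|---|---|---|
| 0.333 | 81.2 | 0.333 | 82.4 |
| 0.833 | 98.6 | 0.833 | 99.8 |
| 1.50 | 100.1 | 1.50 | 98.9 |
| 2.50 | 100.9 | 2.50 | 100.6 |

(readings scatter by 0.5 percentage points)

- the product standing at 2.0 min, as a percentage of the substrate charged
- concentration of partner in solution at 2.0 min, in percent of saturation

- given per volume of solution although it is solid: solid reagent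
- the analysis behind the earlier runs scatters by 0.5 percentage points, standard deviation
- at the start none of the solid reagent is in solution
- partner is what solid reagent becomes in solution

- The flask holds equal amounts, 1.0 M of substrate against 1.00 equiv of solid reagent, with 1 mol% of catalyst, and the concentration of partner, which dissolves from the solid, sets the order of the rate.
- While solid remains, partner should hold one level and substrate should fall pseudo-first-order. The dawn reading at 0.333 min gives 5.02 min⁻¹, and the winter reading there lies 1.2 percentage points higher, against a scatter of 0.5 points.
- Taking one partner per substrate, the dawn flask then held 0.588 M of solid and partner together; this reckoning uses that amount as a working partner level, an estimate and not the saturation concentration.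
- Once the solid has gone from this flask, partner equals substrate and the rate follows the square of substrate. Counting the whole run as this tail, the first-order constant times the time, times substrate over partner level, is the tail number 17.1.
- The share of substrate left in this flask is the inverse of one plus that number, about 5.53 %, so product stands near 94.5 % and partner near 0.0553 M; this reckoning gives no saturation concentration, so it leaves the percentage of saturation open.
- This reckoning needs equal amounts, so the weighed solid stays untouched.
- The forecast gives 98 % and 11 %, more product than this reckoning, and calls the saturation figure “much better defined”.
- The flask gives 94.7 % and 6.95 %.

    substrate + partner + catalyst → catalyst + product (k = 15.4 M⁻² s⁻¹)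
    solid reagent ⇌ partner, rate k2*(cs2 - [partner]) while solid is left; crystals form when [partner] > cs2 (solubility = 0.760 M, k = 0.373 s⁻¹)

- The rate carries catalyst, partner and substrate, and with equivalents and loadings held, catalyst and partner both scale with substrate, so the tail number goes with the square of the substrate concentration. For the neighbouring flask at 0.40 M it becomes 2.73, which leaves 26.8 % of the substrate. That neighbouring flask holds 25 % of its substrate at 2.00 min, with product at 74.6 % and partner at 0.102 M.

(The runs were generated by integration for an exercise; scatter was added.)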